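**Plan**

1. Phthalide numbering is used: C1 lactone carbonyl, O2, C3 the stereocentre, ring A = C3a, C4, C5, C6, C7, C7a; side chain C1'–C14'. The retrosynthesis first opens the lactone at O2–C1 (methyl ester, silylated C3–OH, both chain ketones as dioxolanes), then cuts ring A at C4–C3a and C7–C7a, restoring a two-carbon bridge across C4 and C7.
2. The enabling feature is ring A itself: C7a carries the acyl carbon C1, the neighbouring C3a carries the carbinol carbon C3, and C5 and C7 carry methoxy groups. C4–C5–C6–C7 is therefore a 1,3-dimethoxycyclohexa-1,3-diene and C3a–C7a a 2-ynoate with ester and carbinol on its two alkyne carbons.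
3. The ynoate is cut at C3–C3a (propiolate plus chain aldehyde) and the chain at C10'–C11' (acyl anion of undec-10-enal onto methyl vinyl ketone).
4. Forward order: chain first (Stetter, dioxolanes, hydroboration, oxidation), then propiolate addition, oxidation, asymmetric reduction and silylation; ring A then arises by cycloaddition and ethene loss; the lactone ring closes last, on acidic deprotection.
5. The only stereocentre, C3, is set by reagent control: Midland reduction of the 4-oxo-2-ynoate with (S)-Alpine-Borane (from (−)-α-pinene). It is carried through steps that neither ionise nor deprotonate it.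

Key step: step 11

Remark: C3 is (S) in the target, and the same spatial arrangement is (S) in the 4-oxygenated 2-ynoates (O > alkynyl > alkyl) and in the benzoates (O > aryl > alkyl), so the descriptor does not change along the route.

**Route**

Step 1
Reactants: 1 1,3-dimethoxybenzene
Product: 2 1,5-dimethoxycyclohexa-1,4-diene
Conditions: Na, EtOH, liq. NH3, THF, −33 °C; H2O work-up, base-washed glassware
Reagents that add atoms: none
Why: Birch reduction of a resorcinol diether protonates the carbon between the two methoxy-bearing carbons and the carbon para to it, so both enol-ether double bonds remain in the unconjugated diene.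

Step 2
Reactants: 2 1,5-dimethoxycyclohexa-1,4-diene
Product: 3 1,3-dimethoxycyclohexa-1,3-diene
Conditions: KNH2 (0.1 equiv), liq. NH3, Et2O, −33 °C; then NH4Cl (0.1 equiv), distillation
Reagents that add atoms: none
Why: Base-catalysed prototropic isomerisation (deprotonation of a doubly allylic CH2, reprotonation of the pentadienyl anion at a terminus) brings the two enol-ether double bonds into conjugation, as known for 2,5-dihydroanisoles; the equilibrium is expected to favour 3, and any 2 left over is a spectator in step 11.

Step 3
Reactants: 4 undec-10-enal; 5 methyl vinyl ketone (but-3-en-2-one)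
Product: 6 pentadec-14-ene-2,5-dione
Conditions: 3-benzyl-5-(2-hydroxyethyl)-4-methylthiazolium chloride (cat.), Et3N, EtOH, 80 °C
Reagents that add atoms: none
Why: Stetter reaction: the thiazolylidene turns the aliphatic aldehyde into an acyl anion equivalent that adds 1,4 to the enone to form the C10'–C11' bond, and the isolated terminal alkene is not an acceptor.

Step 4
Reactants: 6 pentadec-14-ene-2,5-dione
Product: 7 pentadec-14-ene-2,5-dione 2,5-bis(ethylene ketal)
Conditions: HOCH2CH2OH (excess), p-TsOH (cat.), benzene, reflux, Dean–Stark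
Reagents that add atoms: ethane-1,2-diol, OCCO
Why: Acid-catalysed acetalisation with azeotropic removal of water, in which excess diol should trap both carbonyl groups before cyclodehydration of the 1,4-diketone can compete, the standard way to the bis-dioxolane of hexane-2,5-dione.

Step 5
Reactants: 7 pentadec-14-ene-2,5-dione 2,5-bis(ethylene ketal)
Product: 9 15-hydroxypentadecane-2,5-dione 2,5-bis(ethylene ketal), via B-alkyl-9-borabicyclo[3.3.1]nonane 8 (not isolated)
Conditions: 9-BBN, THF, 0 °C → rt; then NaOH, H2O2, 0 °C → rt
Reagents that add atoms: 9-borabicyclo[3.3.1]nonane, [H]B1C2CCCC1CCC2 (boron unit of 8 only; none of it remains in 9); hydrogen peroxide, OO (hydroxyl oxygen of 9)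
Why: Anti-Markovnikov hydroboration of the terminal alkene followed by oxidation of the C–B bond gives the primary alcohol, and dioxolanes are inert to borane and to basic peroxide.

Step 6
Reactants: 9 15-hydroxypentadecane-2,5-dione 2,5-bis(ethylene ketal)
Product: 10 11,14-dioxopentadecanal 11,14-bis(ethylene ketal)
Conditions: Dess–Martin periodinane, NaHCO3, CH2Cl2, 0 °C → rt
Reagents that add atoms: none
Why: Buffered Dess–Martin oxidation stops cleanly at the aldehyde and leaves the acid-labile dioxolanes untouched.

Step 7
Reactants: 10 11,14-dioxopentadecanal 11,14-bis(ethylene ketal); 11 methyl propiolate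
Product: 13 methyl 4-hydroxy-14,17-dioxooctadec-2-ynoate 14,17-bis(ethylene ketal) (racemic), via lithium acetylide 12 (not isolated)
Conditions: n-BuLi, THF, −78 °C; then 10, −78 °C; AcOH/THF quench at −78 °C
Reagents that add atoms: n-butyllithium, [Li]CCCC (lithium of 12 only; none of it remains in 13)
Why: 1,2-Addition of lithium methyl propiolate, which is stable at −78 °C, to the aldehyde forms the C3–C3a bond; the racemic carbinol is acceptable because the centre is reset in steps 8 and 9.

Step 8
Reactants: 13 methyl 4-hydroxy-14,17-dioxooctadec-2-ynoate 14,17-bis(ethylene ketal) (racemic)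
Product: 14 methyl 4,14,17-trioxooctadec-2-ynoate 14,17-bis(ethylene ketal)
Conditions: Dess–Martin periodinane, NaHCO3, CH2Cl2, 0 °C
Reagents that add atoms: none
Why: Dess–Martin oxidation of a propargylic alcohol to the ynone proceeds under neutral conditions free of nucleophiles, which suits the strongly electrophilic 4-oxo-2-ynoate.

Step 9
Reactants: 14 methyl 4,14,17-trioxooctadec-2-ynoate 14,17-bis(ethylene ketal)
Product: 16 methyl (4S)-4-hydroxy-14,17-dioxooctadec-2-ynoate 14,17-bis(ethylene ketal), via borinate ester 15 (not isolated)
Conditions: (S)-Alpine-Borane [B-isopinocampheyl-9-borabicyclo[3.3.1]nonane from (−)-α-pinene] (2 equiv), THF (concentrated), 0 °C → rt; CH3CHO; then HOCH2CH2NH2, Et2O, 0 °C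
Reagents that add atoms: (S)-Alpine-Borane, C[C@@H]1[C@@H](B3C4CCCC3CCC4)C[C@H]2C[C@@H]1C2(C)C (9-borabicyclononyl unit of 15 only; none of it remains in 16)
Why: Midland reduction: hydride passes from the pinanyl C–H to the carbonyl through a boat-like six-membered transition state with the slender alkynyl group in the crowded position, so the reagent from (−)-α-pinene should give the (S)-carbinol, the sense established for alk-1-yn-3-ones and alkyl 4-oxoalk-2-ynoates; the ester and dioxolanes are not reduced.

Step 10
Reactants: 16 methyl (4S)-4-hydroxy-14,17-dioxooctadec-2-ynoate 14,17-bis(ethylene ketal)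
Product: 17 methyl (4S)-4-(tert-butyldimethylsilyloxy)-14,17-dioxooctadec-2-ynoate 14,17-bis(ethylene ketal)
Conditions: TBSCl, imidazole, DMF, 0 °C → rt
Reagents that add atoms: tert-butyldimethylsilyl chloride, CC(C)(C)[Si](C)(C)Cl
Why: Standard imidazole-mediated silylation of a secondary alcohol, which removes the free hydroxyl that could add to enol ethers or ynoates during the thermal step and does not touch the C–O bond of the stereocentre.

Step 11
Reactants: 3 1,3-dimethoxycyclohexa-1,3-diene; 17 methyl (4S)-4-(tert-butyldimethylsilyloxy)-14,17-dioxooctadec-2-ynoate 14,17-bis(ethylene ketal)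
Product: 19 methyl 2-[(1S)-1-(tert-butyldimethylsilyloxy)-11,14-dioxopentadecyl]-4,6-dimethoxybenzoate 11,14-bis(ethylene ketal), via bicyclo[2.2.2]octadiene adduct 18 (not isolated)
Conditions: 3 (4 equiv), neat, 2,6-di-tert-butyl-4-methylphenol (cat.), degassed sealed tube, 180 °C; volatiles removed in vacuo
Reagents that add atoms: none
Why: The electron-rich diene 3 and the electron-poor ynoate 17 combine in a concerted, normal-electron-demand [4+2] cycloaddition to give bicyclo[2.2.2]octa-2,5-diene 18, which at the same temperature loses its ethano bridge as ethene by retro-[4+2] reaction, driven irreversibly by aromatisation. The closest known reaction type is the Alder–Rickert synthesis of 6-substituted 2,4-dimethoxybenzoates from alkoxycyclohexadienes and alk-2-ynoates. Ring A closes by cycloaddition, the bonds C4–C3a and C7–C7a forming together across the diene termini, and is aromatised by the cycloreversion. No stereocentre is created: the bridgehead centres of 18 vanish on aromatisation, and the (S)-carbinol centre is a spectator because the medium is neutral and no bond to it is broken. The selectivity required is regiochemical and is secured by polarisation: the unsubstituted diene terminus, which has the largest HOMO coefficient as the vinylogous β-carbon of both enol ethers, bonds to the ynoate β-carbon, which has the largest LUMO coefficient, so the ester carbon ends beside the methoxy-bearing terminus and the 2,4-dimethoxy-6-alkyl pattern results.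

Step 12
Reactants: 19 methyl 2-[(1S)-1-(tert-butyldimethylsilyloxy)-11,14-dioxopentadecyl]-4,6-dimethoxybenzoate 11,14-bis(ethylene ketal)
Product: 21 (3S)-5,7-dimethoxy-3-(10,13-dioxotetradecyl)-2-benzofuran-1(3H)-one (CJ-13,015), via hydroxy diketo ester 20 (not isolated)
Conditions: HCl (2 M aq.), THF, 45 °C
Reagents that add atoms: water, O
Why: Aqueous acid hydrolyses both dioxolanes and the silyl ether, and the freed benzylic hydroxyl closes the five-membered lactone on the ortho methyl ester by acyl substitution with retention at C3; a benzylic cation at C3 is disfavoured because the ester is ortho and both methoxy groups are meta, and aqueous acid does not dehydrate the 1,4-diketone.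

**Compound list**

1 | 1,3-dimethoxybenzene | COc1cccc(OC)c1 | starting material
2 | 1,5-dimethoxycyclohexa-1,4-diene | COC1=CCC=C(OC)C1 | intermediate
3 | 1,3-dimethoxycyclohexa-1,3-diene | COC1=CC(OC)=CCC1 | intermediate
4 | undec-10-enal | C=CCCCCCCCCC=O | starting material
5 | methyl vinyl ketone (but-3-en-2-one) | CC(=O)C=C | starting material
6 | pentadec-14-ene-2,5-dione | C=CCCCCCCCCC(=O)CCC(C)=O | intermediate
7 | pentadec-14-ene-2,5-dione 2,5-bis(ethylene ketal) [2-(dec-9-en-1-yl)-2-[2-(2-methyl-1,3-dioxolan-2-yl)ethyl]-1,3-dioxolane] | C=CCCCCCCCCC1(CCC2(C)OCCO2)OCCO1 | intermediate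
8 | 9-(11,14-dioxopentadecyl)-9-borabicyclo[3.3.1]nonane 11,14-bis(ethylene ketal) (formed in the flask, not isolated) | C12CCCC(CCC1)B2CCCCCCCCCCC3(CCC4(C)OCCO4)OCCO3 | intermediate
9 | 15-hydroxypentadecane-2,5-dione 2,5-bis(ethylene ketal) | OCCCCCCCCCCC1(CCC2(C)OCCO2)OCCO1 | intermediate
10 | 11,14-dioxopentadecanal 11,14-bis(ethylene ketal) | O=CCCCCCCCCCC1(CCC2(C)OCCO2)OCCO1 | intermediate
11 | methyl propiolate (methyl prop-2-ynoate) | COC(=O)C#C | starting material
12 | methyl 3-lithioprop-2-ynoate (formed in the flask, not isolated) | COC(=O)C#C[Li] | intermediate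
13 | methyl 4-hydroxy-14,17-dioxooctadec-2-ynoate 14,17-bis(ethylene ketal), racemic | COC(=O)C#CC(O)CCCCCCCCCC1(CCC2(C)OCCO2)OCCO1 | intermediate
14 | methyl 4,14,17-trioxooctadec-2-ynoate 14,17-bis(ethylene ketal) | COC(=O)C#CC(=O)CCCCCCCCCC1(CCC2(C)OCCO2)OCCO1 | intermediate
15 | methyl (4S)-4-(9-borabicyclo[3.3.1]nonan-9-yloxy)-14,17-dioxooctadec-2-ynoate 14,17-bis(ethylene ketal) (formed in the flask, not isolated) | COC(=O)C#C[C@@H](OB1C2CCCC1CCC2)CCCCCCCCCC3(CCC4(C)OCCO4)OCCO3 | intermediate
16 | methyl (4S)-4-hydroxy-14,17-dioxooctadec-2-ynoate 14,17-bis(ethylene ketal) | COC(=O)C#C[C@@H](O)CCCCCCCCCC1(CCC2(C)OCCO2)OCCO1 | intermediate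
17 | methyl (4S)-4-(tert-butyldimethylsilyloxy)-14,17-dioxooctadec-2-ynoate 14,17-bis(ethylene ketal) | COC(=O)C#C[C@@H](O[Si](C)(C)C(C)(C)C)CCCCCCCCCC1(CCC2(C)OCCO2)OCCO1 | intermediate
18 | methyl 3-[(1S)-1-(tert-butyldimethylsilyloxy)-11,14-dioxopentadecyl]-1,5-dimethoxybicyclo[2.2.2]octa-2,5-diene-2-carboxylate 11,14-bis(ethylene ketal), both bridgehead diastereomers (formed in the flask, not isolated) | COC12CCC(C(OC)=C1)C([C@@H](O[Si](C)(C)C(C)(C)C)CCCCCCCCCC3(CCC4(C)OCCO4)OCCO3)=C2C(=O)OC | intermediate
19 | methyl 2-[(1S)-1-(tert-butyldimethylsilyloxy)-11,14-dioxopentadecyl]-4,6-dimethoxybenzoate 11,14-bis(ethylene ketal) | COC(=O)c1c(OC)cc(OC)cc1[C@@H](O[Si](C)(C)C(C)(C)C)CCCCCCCCCC2(CCC3(C)OCCO3)OCCO2 | intermediate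
20 | methyl 2-[(1S)-1-hydroxy-11,14-dioxopentadecyl]-4,6-dimethoxybenzoate (formed in the flask, not isolated) | COC(=O)c1c(OC)cc(OC)cc1[C@@H](O)CCCCCCCCCC(=O)CCC(C)=O | intermediate
21 | (3S)-5,7-dimethoxy-3-(10,13-dioxotetradecyl)-2-benzofuran-1(3H)-one (CJ-13,015) | COc1cc(OC)c2c(c1)[C@H](CCCCCCCCCC(=O)CCC(C)=O)OC2=O | target

**Step count and risks**

Total step count: 12. Longest linear sequence: 10 steps (steps 3–12, from undec-10-enal); the diene branch adds steps 1 and 2.

Steps most likely to fail:

1. Step 11. The cycloaddition onto the internal, γ-branched ynoate may be slower than the thermal loss of the diene, by disproportionation to the arene and by drift back to the unconjugated isomer, so that conversion stalls. The fallback sets out from 17 and comes back at 19, and uses a diene that is formed fully conjugated and regiodefined. Kinetic deprotonation of commercial 3-methoxycyclohex-2-en-1-one at C6 with LiN(i-Pr)2 in THF at −78 °C and O-silylation with Me3SiCl should give 1-methoxy-3-(trimethylsilyloxy)cyclohexa-1,3-diene F1. Heating F1 with 17 under the conditions of step 11 should give, with the same polarisation-controlled orientation, methyl 3-[(1S)-1-(tert-butyldimethylsilyloxy)-11,14-dioxopentadecyl]-1-methoxy-5-(trimethylsilyloxy)bicyclo[2.2.2]octa-2,5-diene-2-carboxylate 11,14-bis(ethylene ketal) F2. Loss of ethene then gives methyl 2-[(1S)-1-(tert-butyldimethylsilyloxy)-11,14-dioxopentadecyl]-6-methoxy-4-(trimethylsilyloxy)benzoate 11,14-bis(ethylene ketal) F3. Methanolysis of the aryl silyl ether (K2CO3, MeOH, 0 °C), which spares the secondary silyl ether, gives methyl 2-[(1S)-1-(tert-butyldimethylsilyloxy)-11,14-dioxopentadecyl]-4-hydroxy-6-methoxybenzoate 11,14-bis(ethylene ketal) F4. O-Methylation of this phenol (MeI, K2CO3, acetone) returns the route to 19.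

2. Step 9. If hydride transfer is slow, the reagent can dissociate into α-pinene and 9-borabicyclo[3.3.1]nonane, which reduces the ynone without facial preference, so the enantiomeric purity of the carbinol erodes. The fallback sets out from 10 (with 11) and comes back at 16, replacing steps 7–9 by one catalytic asymmetric alkynylation: Me2Zn with the ProPhenol ligand (cat.) and Ph3P=O (cat.) in toluene at 4 °C adds methyl propiolate directly to the aldehyde. The ligand antipode is selected, and the configuration confirmed by Mosher ester analysis, so that the (S)-alcohol 16 is obtained. This path makes no further compound (none F0).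

3. Step 12. Hydrolysis of the hindered benzylic silyl ether may lag behind ketal cleavage, and forcing the acid could then bring on aldol or cyclodehydration reactions of the free 1,4-diketone. The fallback sets out from 19 and comes back at 21, separating the two events. Bu4NF in THF at 0 °C → rt removes the silyl group, and the alkoxide closes the lactone on the neighbouring methyl ester to give (3S)-5,7-dimethoxy-3-(10,13-dioxotetradecyl)-2-benzofuran-1(3H)-one 10,13-bis(ethylene ketal) F5. Mild hydrolysis (pyridinium p-toluenesulfonate, acetone/H2O, 50 °C) then frees both ketones to give 21.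

**Further compounds**

F1 | step 11 | 1-methoxy-3-(trimethylsilyloxy)cyclohexa-1,3-diene | COC1=CC(O[Si](C)(C)C)=CCC1
F2 | step 11 | methyl 3-[(1S)-1-(tert-butyldimethylsilyloxy)-11,14-dioxopentadecyl]-1-methoxy-5-(trimethylsilyloxy)bicyclo[2.2.2]octa-2,5-diene-2-carboxylate 11,14-bis(ethylene ketal) | COC12CCC(C(O[Si](C)(C)C)=C1)C([C@@H](O[Si](C)(C)C(C)(C)C)CCCCCCCCCC3(CCC4(C)OCCO4)OCCO3)=C2C(=O)OC
F3 | step 11 | methyl 2-[(1S)-1-(tert-butyldimethylsilyloxy)-11,14-dioxopentadecyl]-6-methoxy-4-(trimethylsilyloxy)benzoate 11,14-bis(ethylene ketal) | COC(=O)c1c(OC)cc(O[Si](C)(C)C)cc1[C@@H](O[Si](C)(C)C(C)(C)C)CCCCCCCCCC2(CCC3(C)OCCO3)OCCO2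
F4 | step 11 | methyl 2-[(1S)-1-(tert-butyldimethylsilyloxy)-11,14-dioxopentadecyl]-4-hydroxy-6-methoxybenzoate 11,14-bis(ethylene ketal) | COC(=O)c1c(OC)cc(O)cc1[C@@H](O[Si](C)(C)C(C)(C)C)CCCCCCCCCC2(CCC3(C)OCCO3)OCCO2
F0 | step 9 | none | none
F5 | step 12 | (3S)-5,7-dimethoxy-3-(10,13-dioxotetradecyl)-2-benzofuran-1(3H)-one 10,13-bis(ethylene ketal) | COc1cc(OC)c2c(c1)[C@H](CCCCCCCCCC3(CCC4(C)OCCO4)OCCO3)OC2=O
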